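## The problem

The target (20) is a labdane in which a trans-fused decalin (rings A and B) carries at C9 a spiro-linked oxolane (the 9α,13-ether), which is itself spiro-fused at C13 to a γ-lactone (C14–C15(=O)–O–C16). Six stereocentres must be set: C5, C6, C8, C9, C10 and C13. C9 and C10 are adjacent fully substituted carbons, and the C9 oxygen sits on the α face, the face from which a nucleophile would add to a C9 carbonyl, so the C9–C11 bond cannot be made by plain carbonyl addition. The axial 10β-methyl is the main control element of the bicycle: it closes the β face and can direct the ring fusion at C5, hydride delivery to C6 (axial 6β-oxygen) and oxygen delivery to C9, while the 8α-methyl is the equatorial, thermodynamically preferred epimer next to a C9 carbonyl. C13 is insulated from the decalin by the ether oxygen and has no strong controller. The fragile functions are the β-alkoxy lactone (retro-oxa-Michael under base), the tertiary C9–O bond (ionisation under acid) and the hindered 6β-acetate, which would not survive hydride or organometallic reagents. The feature that opens the route is that thirteen skeletal carbons (ring A, C1–C5 and C10, with its three methyls; C6 as a carbonyl; C7; C8; the C8 methyl) are those of β-damascone (1), a cross-conjugated dienone in which C8 and C10 are the β-carbons of two enones sharing the C6 carbonyl. Only C9 is missing between them, and nitromethane (2), a one-carbon double donor and latent carbonyl, can bridge C8 and C10 and end as the C9 ketone.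

## Retrosynthesis

**Acetate (20 ⇒ 19).** The C6–O acyl bond is cut first. The acetate is the only group that no earlier step needs and that several earlier steps would destroy. Alcohol 19 has a single hydroxyl, so the forward step only asks for acylation of a hindered axial alcohol.

**Oxolane C13–O bond (19 ⇒ 18).** Cutting O–C13 reveals butenolide 18, whose β-carbon is C13, and the tertiary 9α-alcohol. Cutting O–C9 instead would require substitution at a tertiary carbon with loss of the C9 configuration. The precursor has one ring and one stereocentre fewer. The forward reaction is a 5-exo-trig oxa-Michael addition; it must deliver C13 without a strong bias, so reversibility, separation and recycling are planned for.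

**Butenolide from furan (18 ⇒ 16 ⇒ 14).** No skeletal bond is cut. The β-substituted butenolide is traced to 3-substituted furan 14 through γ-hydroxybutenolide 16. The furan is a robust carrier of C13–C16 through the organometallic step. The forward steps must place the carbonyl at C15, the carbon remote from the substituent.

**C11–C12 bond (14 ⇒ 9 + 13).** The side chain is cut at C11–C12, not at C9–C11. A carbon nucleophile adding to a C9 ketone would enter from the α face and leave the hydroxyl on the β face, the wrong epimer. Opening spiro-epoxide 9 at C11 leaves the C9–O bond untouched. The nucleophile 13 comes from 3-furanmethanol (10) via chloride 12. The forward step asks for attack at a neopentyl-type CH2 by an ambident furylmethyl reagent.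

**Epoxide oxygen and C9=C11 (9 ⇒ 8 ⇒ 7).** The epoxide is traced to exocyclic alkene 8 and this to ketone 7. The C10 methyl should send the peracid to the α face, which is the C9 configuration required. The precursor 7 is a simple hydroxy decalone.

**C9 carbonyl and C6 alcohol (7 ⇒ 5 ⇒ 4).** The C9 ketone comes from a secondary nitro group (Nef reaction) and the 6β-alcohol from the C6 ketone. Reduction is placed before the Nef reaction, so the two carbonyls never coexist and need no differentiation. Removing the C6 carbonyl also removes the retro-Michael path that could reopen ring B.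

**C9–C10 bond, ring B (4 ⇒ 3).** This is the key cut. Nitro decalone 4 is opened between C9 and C10 to monocyclic δ-nitro ketone 3, which has one stereocentre. Making C9–C10 first and C8–C9 second would need an intermolecular addition to the hindered C10. Cuts through C5–C10 or C4–C5 lead to annulation or cycloaddition routes that start further from the target. The forward reaction asks a nitronate to add to a fully substituted, twisted enone carbon and to relay C8 to C10.

**C8–C9 bond (3 ⇒ 1 + 2).** The remaining bond is the conjugate addition of nitromethane to the crotonyl unit of 1. It is chemoselective because the ring enone is the poorer acceptor, and it must be enantioselective because C8 controls everything after it.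

## Roads not taken

**Alternative 1:** The oxolane is cut through C12=C13 of spiro 2,3-dihydrofuran A2. The forward key step is a carbonyl–olefin metathesis: a titanium alkylidene formed at the terminal alkene of the 9β-allyl group of tertiary benzyloxyacetate A1 olefinates the ester carbonyl.
- Merits: C13 becomes an enol ether carbon, so the acetate arm could be added to an oxocarbenium ion irreversibly, and the order of introducing the two arms could be swapped to reach either C13 epimer. This is a better handle on C13 than the chosen plan has.
- Weak points: the plan does not build the decalin at all. It needs acylation of the very hindered axial tertiary 9α-alcohol, stoichiometric titanium reagents on a hindered ester, and a C6 ketal that must later be removed, reduced and acetylated. The 9β-allyl carbinol still has to come from the same α-epoxide.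
- Comparison: the chosen plan sets against the better C13 control a decalin carrying both oxygens after four steps and an endgame of four steps from epoxide 9, with the wrong C13 epimer recyclable. The oxocarbenium idea is kept as a fallback.

**Alternative 2:** Both C–O bonds at C6 and C9 are cut, leading to ring B 6,8-diene A3. Singlet oxygen adds across C6 and C9 from the α face to give endoperoxide A4.
- Merits: both oxygens arrive in one step with the side chain already in place, and the 9α-configuration is correct.
- Weak points: the C6 oxygen arrives α and the target needs β, so an oxidation–reduction detour follows. C8 must then be set by hydrogenating the 7,8-alkene from the hindered β face in the presence of the butenolide alkene. Diene A3 contains the whole labdane skeleton, so no skeletal simplification is achieved. Ene reactions at the allylic methyl and at C11 compete.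
- Comparison: this road is more economical for the oxygenation itself. The chosen plan sets against it that it forms the skeleton, fixes C8 first and obtains 6β directly by hydride delivery.

**Alternative 3:** Ring A is cut at C1–C10 and C4–C5. An enantioselective Diels–Alder reaction of 2,6-dimethyl-1,4-benzoquinone A5 with 4-methylpenta-1,3-diene A6, under a chiral oxazaborolidinium Lewis acid, gives cis-fused enedione A7.
- Merits: it is convergent, sets the C10 quaternary centre under catalyst control, and delivers both carbonyls and the C8 methyl. Its reaction class has direct precedent, which the chosen key step lacks.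
- Weak points: diene A6 carries a Z-methyl at the reacting terminus and populates the s-cis form poorly. The bond from its fully substituted terminus to C5 is made next to the new quaternary C10. The cis fusion must be epimerised at C5, and two carbonyls and two alkenes must then be told apart.
- Comparison: the chosen plan sets against the better precedent a cheap starting material holding thirteen of the carbons, C8 fixed before ring closure, a trans-decalin in two steps, and C6 and C9 differentiated by construction (carbonyl versus nitro).

Key step: step 2

Remark on names: locants follow labdane numbering throughout. "11-Nordrimane" means the 4,4,8,10-tetramethyldecalin core, and "drimane" the same core with C11 on C9.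

Assumption: the thiourea from 9-amino(9-deoxy)-epi-quinidine is taken to give the (R)-adduct 3, by analogy with its sense of induction on aryl enones and allowing for the priority change from aryl to methyl; if the sense is opposite, the quinine-derived pseudoenantiomer is used.

## Steps

Step 1
Reactants: 1 β-damascone; 2 nitromethane
Product: 3 (R)-3-methyl-4-nitro-1-(2,6,6-trimethylcyclohex-1-en-1-yl)butan-1-one
Conditions: 2 (10 equiv), 9-amino(9-deoxy)-epi-quinidine 3,5-bis(trifluoromethyl)phenylthiourea (10 mol%), toluene, 25 °C
Reagents that add atoms: none
Why: Bifunctional amine–thiourea catalysis of the nitro-Michael addition to an enone: the thiourea binds the crotonyl carbonyl and the quinuclidine delivers the nitronate to one face of the β-carbon, which sets C8 (R). Only the crotonyl double bond reacts, because the ring A double bond is tetrasubstituted and twisted out of conjugation; excess nitromethane suppresses double addition.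

Step 2
Reactants: 3 (R)-3-methyl-4-nitro-1-(2,6,6-trimethylcyclohex-1-en-1-yl)butan-1-one
Product: 4 (5S,8R,9S,10S)-9-nitro-11-nordriman-6-one
Conditions: DBU (1.5 equiv), MeCN, 25 → 70 °C
Reagents that add atoms: none
Why: Proposed new method: DBU deprotonates C9, and the nitronate carbon adds to C10, the β-carbon of the ring A enone, in a 6-endo-trig conjugate addition that closes ring B and gives the C5=C6 enolate, which is protonated at C5; the closest known reaction type is the second stage of the double Michael addition of nitromethane to divinyl ketones, which gives 4-nitrocyclohexanones by the same endo mode, whereas a β,β-disubstituted acceptor twisted out of conjugation by its flanking methyl groups has no precedent. The step relies on three things: the reacting carbons are held in one chain, no other electrophile is within reach of the nitronate (attack on C6 would give a four-membered ring), and the adduct should be the thermodynamic sink because a C–C σ bond replaces a poorly conjugated π bond. C10 is set in a half-chair transition state in which C9 approaches perpendicular to the enone plane, the C10 methyl is forced pseudoaxial by ring A, and the C8 methyl takes the equatorial position to avoid a 1,3-diaxial contact with it, which places H-8 and the C10 methyl on the same face (8α-methyl, 10β-methyl). C5 lies α to the C6 carbonyl and is set by protonation under equilibrating conditions, expected to favour the trans ring fusion. C9 lies α to the nitro group and should equilibrate to the equatorial 9β-epimer; its configuration is erased in step 4, so either epimer serves. The selectivity that matters is the face of C10 relative to C8, and it is secured by the enantiopure C8 centre from step 1.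

Step 3
Reactants: 4 (5S,8R,9S,10S)-9-nitro-11-nordriman-6-one
Product: 5 (5S,6R,8R,9S,10S)-9-nitro-11-nordriman-6-ol
Conditions: NaBH4, MeOH/THF, 0 °C
Reagents that add atoms: none
Why: Borohydride reduction of the ketone; the β face of C6 is closed by the syn-axial methyl groups on C4 and C10, so hydride arrives from the α face and gives the axial 6β-alcohol (6R). The nitro group is inert to NaBH4, and removing the C6 carbonyl blocks retro-Michael opening of ring B.

Step 4
Reactants: 5 (5S,6R,8R,9S,10S)-9-nitro-11-nordriman-6-ol
Product: 7 (5S,6R,8R,10S)-6-hydroxy-11-nordriman-9-one, via sodium nitronate 6 (not isolated)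
Conditions: NaOMe, MeOH, 0 °C; then O3, MeOH/CH2Cl2, −78 °C; N2 purge
Reagents that add atoms: ozone, [O-][O+]=O
Why: Oxidative Nef reaction: the secondary nitro group is deprotonated to nitronate 6 and its C=N bond is cleaved by ozone to the C9 ketone, a variant that avoids strong acid and tolerates the free alcohol. The 8α-methyl is already the equatorial, preferred epimer next to the new carbonyl.

Step 5
Reactants: 7 (5S,6R,8R,10S)-6-hydroxy-11-nordriman-9-one
Product: 8 (5S,6R,8R,10S)-drim-9(11)-en-6-ol
Conditions: Ph3PCH3Br, KOtBu (excess), toluene, 90 °C
Reagents that add atoms: methyltriphenylphosphonium bromide, C[P+](c1ccccc1)(c1ccccc1)c1ccccc1.[Br-]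
Why: Wittig methylenation with excess ylide at elevated temperature, the standard answer to α-branched hindered ketones; one equivalent of base is spent on the C6 hydroxyl. Any enolisation toward C8 returns the equatorial 8α-methyl epimer.

Step 6
Reactants: 8 (5S,6R,8R,10S)-drim-9(11)-en-6-ol
Product: 9 (5S,6R,8R,9R,10S)-9,11-epoxydriman-6-ol
Conditions: mCPBA, CH2Cl2/aq. NaHCO3 (two-phase), 0 °C
Reagents that add atoms: mCPBA, OOC(=O)c1cccc(Cl)c1
Why: Prilezhaev epoxidation of the 1,1-disubstituted alkene; the axial 10β-methyl next to C9 shields the β face, so oxygen should arrive from the α face and set C9 with an axial C–O bond (9R). The bicarbonate phase protects the acid-sensitive tertiary epoxide.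

Step 7
Reactants: 10 3-furanmethanol
Product: 12 3-(chloromethyl)furan, via furan-3-ylmethyl methanesulfonate 11 (not isolated)
Conditions: MsCl, LiCl, 2,4,6-collidine, DMF, 0 °C
Reagents that add atoms: lithium chloride, [Li+].[Cl-]
Why: Mesylation and in situ displacement by chloride under non-acidic conditions, the usual way to an acid-sensitive furylmethyl halide. The chloride is used at once because it does not keep.

Step 8
Reactants: 9 (5S,6R,8R,9R,10S)-9,11-epoxydriman-6-ol; 12 3-(chloromethyl)furan
Product: 14 (5S,6R,8R,9R,10S)-15,16-epoxylabda-13(16),14-diene-6,9-diol, via furan-3-ylmethylmagnesium chloride 13 (not isolated)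
Conditions: 12, Mg, THF, 0 °C; then CuI (10 mol%), 9, THF, −30 → 0 °C; aq. NH4Cl
Reagents that add atoms: none
Why: Copper-catalysed SN2 opening of the epoxide by the Grignard reagent at the primary carbon C11 forms the C11–C12 bond and leaves the C9–O bond and the C9 configuration untouched. Copper catalysis at low temperature favours coupling through the exocyclic CH2 of the furylmethyl reagent and suppresses Lewis-acid rearrangement of the epoxide; one equivalent of reagent is consumed by the C6 hydroxyl.

Step 9
Reactants: 14 (5S,6R,8R,9R,10S)-15,16-epoxylabda-13(16),14-diene-6,9-diol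
Product: 16 (5S,6R,8R,9R,10S)-6,9,16-trihydroxylabd-13-en-15,16-olide, via furan endoperoxide 15 (not isolated)
Conditions: O2, hν (visible), rose bengal (cat.), iPr2NEt, CH2Cl2, −78 °C
Reagents that add atoms: dioxygen, O=O
Why: [4+2] cycloaddition of singlet oxygen to the furan gives endoperoxide 15, from which the hindered amine removes the less hindered bridgehead proton (H-15), so that C15 becomes the lactone carbonyl and C16 the hemiacetal carbon. This is the regiochemistry the target needs; C16 is formed as a mixture and loses its stereocentre in step 10.

Step 10
Reactants: 16 (5S,6R,8R,9R,10S)-6,9,16-trihydroxylabd-13-en-15,16-olide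
Product: 18 (5S,6R,8R,9R,10S)-6,9-dihydroxylabd-13-en-15,16-olide, via sodium hydroxy carboxylate 17 (not isolated)
Conditions: NaBH4, EtOH, 0 °C; then 1 M HCl to pH 2
Reagents that add atoms: none
Why: The γ-hydroxybutenolide is in equilibrium with its open formyl carboxylate, which NaBH4 reduces at the aldehyde; acidification closes the Z-hydroxy carboxylate 17 to the butenolide with the carbonyl at C15. The conjugated lactone is not reduced under these conditions.

Step 11
Reactants: 18 (5S,6R,8R,9R,10S)-6,9-dihydroxylabd-13-en-15,16-olide
Product: 19 (5S,6R,8R,9R,10S,13S)-6-hydroxy-9,13-epoxylabdan-15,16-olide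
Conditions: KOtBu (0.2 equiv), THF, −20 → 0 °C
Reagents that add atoms: none
Why: Intramolecular oxa-Michael addition (5-exo-trig) of the C9 alkoxide to C13, the β-carbon of the butenolide, closes the oxolane and creates the spiro centre C13. The addition is reversible under alkoxide catalysis, so the C13 epimers should form according to their stability; no strong bias is expected, the (13S)-isomer is separated and the (13R)-isomer is returned to the same conditions.

Step 12
Reactants: 19 (5S,6R,8R,9R,10S,13S)-6-hydroxy-9,13-epoxylabdan-15,16-olide
Product: 20 (5S,6R,8R,9R,10S,13S)-6-acetoxy-9,13-epoxylabdan-15,16-olide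
Conditions: Ac2O, DMAP, pyridine, 40 °C
Reagents that add atoms: acetic anhydride, CC(=O)OC(C)=O
Why: DMAP-catalysed acylation of the only remaining hydroxyl; the axial 6β-alcohol is hindered by the C4 and C10 methyl groups and needs the nucleophilic catalyst and gentle warming. The medium is too weakly basic to reopen the β-alkoxy lactone.

## Compound list

1 | β-damascone, (E)-1-(2,6,6-trimethylcyclohex-1-en-1-yl)but-2-en-1-one | C/C=C/C(=O)C1=C(C)CCCC1(C)C | starting material
2 | nitromethane | C[N+](=O)[O-] | starting material
3 | (R)-3-methyl-4-nitro-1-(2,6,6-trimethylcyclohex-1-en-1-yl)butan-1-one | [O-][N+](=O)C[C@H](C)CC(=O)C1=C(C)CCCC1(C)C | intermediate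
4 | (5S,8R,9S,10S)-9-nitro-11-nordriman-6-one; trans-fused, 8α-methyl, 9β-nitro; (3R,4S,4aS,8aS)-3,4a,8,8-tetramethyl-4-nitrooctahydronaphthalen-1(2H)-one | O=C1C[C@@H](C)[C@H]([N+](=O)[O-])[C@@]2(C)CCCC(C)(C)[C@H]12 | intermediate
5 | (5S,6R,8R,9S,10S)-9-nitro-11-nordriman-6-ol (6β-hydroxy) | O[C@@H]1C[C@@H](C)[C@H]([N+](=O)[O-])[C@@]2(C)CCCC(C)(C)[C@H]12 | intermediate
6 | sodium nitronate of 5 (C9=N) | O[C@@H]1C[C@@H](C)C(=[N+]([O-])[O-])[C@@]2(C)CCCC(C)(C)[C@H]12.[Na+] | intermediate
7 | (5S,6R,8R,10S)-6-hydroxy-11-nordriman-9-one; (2R,4R,4aS,8aS)-4-hydroxy-2,5,5,8a-tetramethyloctahydronaphthalen-1(2H)-one | O[C@@H]1C[C@@H](C)C(=O)[C@@]2(C)CCCC(C)(C)[C@H]12 | intermediate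
8 | (5S,6R,8R,10S)-drim-9(11)-en-6-ol (9-methylene, 6β-hydroxy, 8α-methyl) | O[C@@H]1C[C@@H](C)C(=C)[C@@]2(C)CCCC(C)(C)[C@H]12 | intermediate
9 | (5S,6R,8R,9R,10S)-9,11-epoxydriman-6-ol (spiro-oxirane, oxygen α) | O[C@@H]1C[C@@H](C)[C@]2(CO2)[C@@]3(C)CCCC(C)(C)[C@H]13 | intermediate
10 | 3-furanmethanol | OCc1ccoc1 | starting material
11 | furan-3-ylmethyl methanesulfonate | CS(=O)(=O)OCc1ccoc1 | intermediate
12 | 3-(chloromethyl)furan | ClCc1ccoc1 | intermediate
13 | furan-3-ylmethylmagnesium chloride | Cl[Mg]Cc1ccoc1 | intermediate
14 | (5S,6R,8R,9R,10S)-15,16-epoxylabda-13(16),14-diene-6,9-diol (6β,9α-diol, 3-substituted furan) | O[C@@H]1C[C@@H](C)[C@](O)(CCc2ccoc2)[C@@]3(C)CCCC(C)(C)[C@H]13 | intermediate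
15 | furan 2,5-endoperoxide of 14 (2,3,7-trioxabicyclo[2.2.1]hept-5-ene, side chain on C5; diastereomer mixture) | O[C@@H]1C[C@@H](C)[C@](O)(CCC2=CC3OOC2O3)[C@@]4(C)CCCC(C)(C)[C@H]14 | intermediate
16 | (5S,6R,8R,9R,10S)-6,9,16-trihydroxylabd-13-en-15,16-olide (C16 epimers) | O[C@@H]1C[C@@H](C)[C@](O)(CCC2=CC(=O)OC2O)[C@@]3(C)CCCC(C)(C)[C@H]13 | intermediate
17 | sodium (13Z)-(5S,6R,8R,9R,10S)-6,9,16-trihydroxylabd-13-en-15-oate | O[C@@H]1C[C@@H](C)[C@](O)(CC/C(CO)=C/C(=O)[O-])[C@@]3(C)CCCC(C)(C)[C@H]13.[Na+] | intermediate
18 | (5S,6R,8R,9R,10S)-6,9-dihydroxylabd-13-en-15,16-olide (carbonyl at C15) | O[C@@H]1C[C@@H](C)[C@](O)(CCC2=CC(=O)OC2)[C@@]3(C)CCCC(C)(C)[C@H]13 | intermediate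
19 | (5S,6R,8R,9R,10S,13S)-6-hydroxy-9,13-epoxylabdan-15,16-olide | O[C@@H]1C[C@@H](C)[C@]2(CC[C@]3(COC(=O)C3)O2)[C@@]2(C)CCCC(C)(C)[C@H]12 | intermediate
20 | (5S,6R,8R,9R,10S,13S)-6-acetoxy-9,13-epoxylabdan-15,16-olide | CC(=O)O[C@@H]1C[C@@H](C)[C@]2(CC[C@]3(COC(=O)C3)O2)[C@@]2(C)CCCC(C)(C)[C@H]12 | target

## Step count and least certain steps

Total: 12 steps. Longest linear sequence: 11 steps from 1 (steps 1–6 and 8–12); step 7 is a one-step side branch.

**Step 2 (key step).** The ring closure may simply not take place. The C6 carbonyl and the C5=C10 double bond must approach coplanarity with C7 syn to C10, which costs allylic strain against the C10 methyl, and C10 is fully substituted. Prolonged heating with base could also reverse the first Michael addition and erode C8, and a boat-like closure would give the C10 epimer.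

Fallback, with cationic instead of anionic activation of the same bond: setting out from 1, 3-(trimethylsilyl)propyne is lithiated and converted into diisopropyl [3-(trimethylsilyl)prop-1-yn-1-yl]boronate F1. F1 is added to the crotonyl double bond of 1 under catalysis by a 3,3′-disubstituted binaphthol (enantioselective conjugate alkynylation of an s-cis enone) to give (R)-3-methyl-6-(trimethylsilyl)-1-(2,6,6-trimethylcyclohex-1-en-1-yl)hex-4-yn-1-one F2. TiCl4 in CH2Cl2 at −78 °C then effects an intramolecular Sakurai-type addition of the propargylsilane to the Lewis-acid-activated enone, a reaction class known to form quaternary β-carbons. This closes ring B and gives the allene (5S,8R,10S)-9-ethenylidene-11-nordriman-6-one F3. NaBH4 gives (5S,6R,8R,10S)-9-ethenylidene-11-nordriman-6-ol F4, and ozonolysis of the allene (O3, then Me2S) leaves the C9 ketone, coming back to the route at 7.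

**Step 11.** The addition may stop at an unfavourable equilibrium or show no facial preference at C13, because the two lactone arms differ little in size and the centre is remote from the decalin. The alkoxide may also deprotonate the butenolide at C16 and divert material.

Fallback, an irreversible construction of C13 through an oxocarbenium ion: setting out from 9, the lithium acetylide of benzyl propargyl ether with BF3·OEt2 opens the epoxide at C11 to give (5S,6R,8R,9R,10S)-11-[3-(benzyloxy)prop-1-yn-1-yl]drimane-6,9-diol F5. Ph3PAuCl/AgOTf in MeOH effects 5-endo-dig addition of the C9 hydroxyl to the alkyne and ketalisation, giving the methyl ketal (5S,6R,8R,9R,10S)-16-benzyloxy-13-methoxy-9,13-epoxy-14,15-dinorlabdan-6-ol F6. TMSOTf with CH2=C(OMe)OSiMe2tBu replaces the methoxy group by the acetate arm (Mukaiyama-type ketal substitution) to give methyl (5S,6R,8R,9R,10S,13S)-16-benzyloxy-6-hydroxy-9,13-epoxylabdan-15-oate F7. Hydrogenolysis (H2, Pd/C) and acid-catalysed lactonisation come back to the route at 19. If the nucleophile prefers the other face, the order in which the two C13 arms are introduced is exchanged.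

**Step 8.** The furylmethyl Grignard reagent is ambident and may couple through the ring carbon next to the substituent. Attack at the neopentyl-type C11 is slow, which gives magnesium halide time to rearrange the tertiary epoxide.

Fallback, a sulfone-stabilised, non-ambident carbanion: setting out from 12, PhSO2Na in DMF gives 3-[(phenylsulfonyl)methyl]furan F8. Its lithio derivative (n-BuLi, THF, −78 °C, BF3·OEt2) opens 9 at C11 to give (5S,6R,8R,9R,10S)-12-(phenylsulfonyl)-15,16-epoxylabda-13(16),14-diene-6,9-diol F9 as C12 epimers. Reductive desulfonylation with Na(Hg) and Na2HPO4 in MeOH comes back to the route at 14.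

**Step 1.** Turnover may be slow and facial discrimination incomplete, because this catalyst class is tuned to aryl enones while 1 has a bulky non-aromatic acyl group and a small β-methyl.

Fallback, resolution instead of asymmetric induction: setting out from 1, nitromethane with catalytic DBU gives racemic 3-methyl-4-nitro-1-(2,6,6-trimethylcyclohex-1-en-1-yl)butan-1-one F10. Preparative chromatography on a chiral stationary phase separates it into 3, where the route is rejoined, and the (S)-enantiomer F11, which is discarded.

**Step 6.** Facial selectivity may be poor if the exocyclic alkene is less shielded by the C10 methyl than assumed, and the tertiary epoxide may rearrange under the acidic by-product.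

Fallback, carbon delivered instead of oxygen: setting out from 7, Corey–Chaykovsky methylene transfer (Me3S+ I−, KHMDS, THF, 0 °C) adds CH2 to the C9 carbonyl from whichever face is open and closes the oxirane. If that face is β, as the failure of the epoxidation would imply, the product is 9, where the route is rejoined.

## Further compounds

F1 | step 2 | diisopropyl [3-(trimethylsilyl)prop-1-yn-1-yl]boronate | CC(C)OB(OC(C)C)C#CC[Si](C)(C)C
F2 | step 2 | (R)-3-methyl-6-(trimethylsilyl)-1-(2,6,6-trimethylcyclohex-1-en-1-yl)hex-4-yn-1-one | C[Si](C)(C)CC#C[C@H](C)CC(=O)C1=C(C)CCCC1(C)C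
F3 | step 2 | (5S,8R,10S)-9-ethenylidene-11-nordriman-6-one | O=C1C[C@@H](C)C(=C=C)[C@@]2(C)CCCC(C)(C)[C@H]12
F4 | step 2 | (5S,6R,8R,10S)-9-ethenylidene-11-nordriman-6-ol | O[C@@H]1C[C@@H](C)C(=C=C)[C@@]2(C)CCCC(C)(C)[C@H]12
F5 | step 11 | (5S,6R,8R,9R,10S)-11-[3-(benzyloxy)prop-1-yn-1-yl]drimane-6,9-diol | O[C@@H]1C[C@@H](C)[C@](O)(CC#CCOCc2ccccc2)[C@@]3(C)CCCC(C)(C)[C@H]13
F6 | step 11 | (5S,6R,8R,9R,10S)-16-benzyloxy-13-methoxy-9,13-epoxy-14,15-dinorlabdan-6-ol (C13 epimers) | O[C@@H]1C[C@@H](C)[C@]2(CCC(OC)(COCc3ccccc3)O2)[C@@]4(C)CCCC(C)(C)[C@H]14
F7 | step 11 | methyl (5S,6R,8R,9R,10S,13S)-16-benzyloxy-6-hydroxy-9,13-epoxylabdan-15-oate | O[C@@H]1C[C@@H](C)[C@]2(CC[C@](CC(=O)OC)(COCc3ccccc3)O2)[C@@]4(C)CCCC(C)(C)[C@H]14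
F8 | step 8 | 3-[(phenylsulfonyl)methyl]furan | O=S(=O)(Cc1ccoc1)c1ccccc1
F9 | step 8 | (5S,6R,8R,9R,10S)-12-(phenylsulfonyl)-15,16-epoxylabda-13(16),14-diene-6,9-diol (C12 epimers) | O[C@@H]1C[C@@H](C)[C@](O)(CC(c2ccoc2)S(=O)(=O)c2ccccc2)[C@@]3(C)CCCC(C)(C)[C@H]13
F10 | step 1 | racemic 3-methyl-4-nitro-1-(2,6,6-trimethylcyclohex-1-en-1-yl)butan-1-one | [O-][N+](=O)CC(C)CC(=O)C1=C(C)CCCC1(C)C
F11 | step 1 | (S)-3-methyl-4-nitro-1-(2,6,6-trimethylcyclohex-1-en-1-yl)butan-1-one | [O-][N+](=O)C[C@@H](C)CC(=O)C1=C(C)CCCC1(C)C
F0 | step 6 | none | none
A1 | alternative 1 | 9β-allyl-6,6-ethylenedioxy-11-nordriman-9α-yl 2-(benzyloxy)acetate | C1COC2(O1)C[C@@H](C)[C@](OC(=O)COCc3ccccc3)(CC=C)[C@@]4(C)CCCC(C)(C)[C@H]24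
A2 | alternative 1 | 16-benzyloxy-6,6-ethylenedioxy-9α,13-epoxy-14,15-dinorlabd-12-ene (spiro 2,3-dihydrofuran) | C1COC2(O1)C[C@@H](C)[C@]3(CC=C(COCc5ccccc5)O3)[C@@]4(C)CCCC(C)(C)[C@H]24
A3 | alternative 2 | (5S,10S)-labda-6,8,13-trien-15,16-olide | C1=CC(C)=C(CCC3=CC(=O)OC3)[C@@]2(C)CCCC(C)(C)[C@H]12
A4 | alternative 2 | 6α,9α-epidioxylabda-7,13-dien-15,16-olide | [C@H]1(OO4)C=C(C)[C@]4(CCC3=CC(=O)OC3)[C@@]2(C)CCCC(C)(C)[C@H]12
A5 | alternative 3 | 2,6-dimethyl-1,4-benzoquinone | CC1=CC(=O)C=C(C)C1=O
A6 | alternative 3 | 4-methylpenta-1,3-diene | C=CC=C(C)C
A7 | alternative 3 | cis-fused (5β-H,10β-methyl) 11-nordrima-2,7-diene-6,9-dione | O=C1C=C(C)C(=O)[C@@]2(C)CC=CC(C)(C)[C@@H]12
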